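A value of 0.834, read from Friday's run, was my starting point for judging which flask holds most target at the asked time.

| flask | starting material | reagent | catalyst | temperature | remark | time |
|---|---|---|---|---|---|---|
| Friday's | 0.010 M | 0.47 equiv | 0.5 mol% | 75 °C | run made earlier |  |
| Tuesday's | 0.010 M | 1.9 equiv | 0.5 mol% | 102 °C | run made earlier |  |
| gamma | 0.010 M | 0.950 equiv | 0.5 mol% | 110 °C |  | 10 min |
| alpha | 0.010 M | 0.950 equiv | 0.5 mol% | 80 °C |  | 10 min |
| zeta | 0.010 M | 0.950 equiv | 0.5 mol% | 125 °C |  | 10 min |
| beta | 0.010 M | 0.950 equiv | 0.5 mol% | 95 °C |  | 10 min |

- Friday's (time / min: target / %, starting material / %): 4.00: 12.9, 84.1; 8.00: 15.3, 74.5; 15.0: 15.1, 67.0; 25.0: 11.4, 59.8; 50.0: 8.4, 54.8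
- Tuesday's (time / min: target / %, starting material / %): 0.667: 31.5, 57.2; 1.33: 37.2, 38.3; 2.50: 33.2, 23.6; 4.00: 23.7, 13.8; 8.00: 11.2, 5.5

(scatter of a reading: 0.5 percentage points)

1. the flask with the highest amount of target, in percent of the starting material charged ("all alike" if they lie within 1.5 percentage points) (gamma / alpha / zeta / beta / all alike)
2. final target, as a percentage of the starting material charged, in gamma
3. final target, as a percentage of the starting material charged, in alpha
4. final target, as a percentage of the starting material charged, in zeta
5. final target, as a percentage of the starting material charged, in beta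



Starting material in Friday's run was stalling toward the 0.530 of its charge that remains if one reagent goes per starting material. I therefore wrote a for starting material, b for reagent as its charge minus the conversion, and p for target, all as fractions of the starting material charged. I took making as proportional to ab and loss as proportional to p; at target's peak the two rates are equal for that moment, so their quotient loses time. Friday's peak lay between the readings at 8.00 min and 15.0 min, whose mean ab/p is the opening value, and Tuesday's reading at 1.33 min gave 1.32. Interpolating logarithmically in temperature gave the balance number of alpha, ab/p at a peak, as 0.908.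

The first readings gave second-order constants of 0.111 min⁻¹ and 0.484 min⁻¹, hence 0.145 min⁻¹ for alpha, and with nearly equal charges a = 0.408 and b = 0.358 at 10 min.

Past its peak, I reasoned, target trails the falling line ab/Q from above, so alpha's lower bound was 16.0%. For the upper bound, I let every converted part become target until that line was met, which gave 38.4%. Keeping Friday's first share of 0.811, target per part converted, moved that meeting to a conversion of 41.9%, where target stood at 34.0%, and I used this tighter amount of target as the ceiling. Alpha's reckoned conversion of 59.2% stood beyond that meeting, so I committed to the middle of the two target bounds, 25.0%, and to alpha.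

The forecast named alpha, because “so the coolest flask wins”, with 23% in alpha, 10.5% in beta, 5.2% in gamma and 4.8% in zeta; its alpha lay inside my bracket.

The flasks gave alpha as highest, with 25.6% in alpha, 13.1% in beta, 5.21% in gamma and 2.32% in zeta.

    starting material + reagent ⇌ isomer of the product (K = 3400 M⁻¹, k = 0.110 M⁻¹ s⁻¹, Ea = 86.0 kJ mol⁻¹, ΔH = −25.0 kJ mol⁻¹)
    starting material + reagent ⇌ target (K = 190 M⁻¹, k = 1.10 M⁻¹ s⁻¹, Ea = 58.0 kJ mol⁻¹, ΔH = −65.0 kJ mol⁻¹)
    starting material + reagent → uncatalysed product (k = 0.100 M⁻¹ s⁻¹, Ea = 75.0 kJ mol⁻¹)
    target + catalyst ⇌ isomer of the product + catalyst, rate k4*[catalyst]*[target] forward; the back reaction follows from the equilibrium constant (k = 210 M⁻¹ s⁻¹, Ea = 60.0 kJ mol⁻¹)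
    (constants at 110 °C)

With alpha's own remainders the line stood at 18.0%, less than its target, a quotient of 0.703 beside the make-to-use ratio of 0.732. In the scheme, target's loss runs on catalyst, so for the neighbouring flask with 0.85 mol% catalyst I scaled the balance number to 1.54. Its remainders matched alpha's, which put the line at 10.4%, and that flask held 18.7% target.

Readings and results were generated by integration for substances that don't exist; noise was put on by code.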